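Thursday's run and Sunday's run, charged at 0.014 M and 0.022 M of each hand, reached 24.0 % and 24.1 % at 50.0 min, so I took the percentage as free of the charge.

in all of them: gas 1.2 mM (held)
- Thursday's: left-handed substrate 0.014 M; right-handed substrate 0.014 M; run made earlier
- Sunday's: left-handed substrate 0.022 M; right-handed substrate 0.022 M; run made earlier
- flask: left-handed substrate 0.010 M; right-handed substrate 0.010 M; time 40 min

| run | time / min | left-handed product / % |
|---|---|---|
| Thursday's | 10.0 | 5.3 |
| Thursday's | 20.0 | 12.1 |
| Thursday's | 30.0 | 15.5 |
| Thursday's | 40.0 | 20.9 |
| Thursday's | 50.0 | 24.0 |
| Sunday's | 10.0 | 5.6 |
| Sunday's | 20.0 | 10.0 |
| Sunday's | 30.0 | 15.1 |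
| Sunday's | 40.0 | 20.0 |
| Sunday's | 50.0 | 24.1 |

(readings scatter by 0.5 percentage points)

- reagent is single-handed; left-handed substrate and right-handed substrate are mirror images of each other, charged as a racemate, each of them at the stated concentration
- at the start none of the gas is in solution
- the handed part of reagent does not stay in what it makes, so the products of the two hands are mirror images too

- alpha: doubling the transfer coefficient of the gas, all else as stated
- delta: doubling the saturation concentration of gas, all else as stated

- how much left-handed product there is at 40 min, in percent of the left-handed substrate and right-handed substrate together charged
- the change that raises the amount of left-handed product at 40 min, in percent of the left-handed substrate and right-handed substrate together charged most ("none" if none brings more than 2 percentage points) (alpha / delta / none)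
- amount of left-handed product at 40 min, in percent of the left-handed substrate and right-handed substrate together charged, after delta

I drew the curve as a pseudo-first-order rise towards a level of half the charge, the share that was left-handed substrate. The last readings of the two runs gave my one quantity, the fractional rate 0.0131 /min, the share of the remaining distance to that level covered each minute.

For the flask, my starting slope held straight gave 6.55 % in 10.0 min. My bending curve then reached 20.4 % at 40 min, stood at a quarter of the charge at 52.8 min, and ran on towards half the charge.

If [reagent] followed [gas], my reckoning for delta doubled the fractional rate and gave 32.5 %, a gain of 12 percentage points, more than the margin. I expected little from alpha, because the percentage had not fallen as the charge rose.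

The forecast gave 20.4 %, delta and 32 %, the last slightly below mine, and said of that last step: “The gas order was never tested, so I assume first order”.

The flask gave 20.9 %. Delta brought 13 points and alpha 0.73 points, so the better change was delta, which gave 34.4 %.

    reagent + left-handed substrate → left-handed product (k = 0.280 /M/s)
    reagent + right-handed substrate → right-handed product (k = 0.130 /M/s)
    left-handed substrate ⇌ achiral form (K = 0.850, k = 0.00220 /s)
    right-handed substrate ⇌ achiral form (K = 0.850, k = 0.00220 /s)
    achiral form → waste (k = 5.80 × 10⁻⁵ /s)
    gas ⇌ reagent, rate k6*(csat - [reagent]) (kL = 0.0320 /s)
    reagent → decomposition product (k = 1.50 × 10⁻⁷ /s)

At 40.0 min the flask held 19.9 % as achiral form, for which the fractional rate has no term, yet my curve stood 0.50 points below the left-handed product, about one scatter. The neighbouring flask was the same one read at 1.5 h, and there the fractional rate gave 34.6 %. That neighbour held 11.6 % as achiral form and 37.3 % of left-handed product, 2.7 points above my curve.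

The data were generated by integration for an exercise, and the scatter is random.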